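**Plan**

- Retrosynthesis: remove the PMB ether; cut the Z C1′=C2′ alkene by cross-metathesis into vinyl lactone 4 and side-chain alkene 18; in 4 cut C4–C5 and O1–C6 together, which leaves (Z)-3-iodoacrylic acid and butadiene; cut 18 at C7′–C8′ (aldol) and around (R)-epichlorohydrin (C3′–C5′).
- Enabling feature: in the pyranone ring, O1 sits on C6, which is allylic to C1′=C2′, and O1–C2(=O)–C3=C4 is a cis-acrylate. A carboxyl-bearing vinylpalladium can therefore add across C5=C6 of a 1,3-diene and close on C6 through an η3-allyl spanning C6–C1′–C2′.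
- Forward: the ring is made first, in one step from two feedstocks. The chain is built from C3′ to C10′ (two epoxide openings, aldol, Evans–Tishchenko), joined to the ring by Z-selective cross-metathesis, then deprotected.
- Stereochemistry: C6 from the chiral ligand on palladium; C4′ bought with (R)-epichlorohydrin; C8′ relayed from C4′ (1,5-anti boron aldol); C6′ relayed from C8′ (1,3-anti Evans–Tishchenko, which also places the acetate on O8′); Z-alkene from the metathesis catalyst.

Key step: step 1

Remark: compounds 1, 2, 5, 7 and 13 are taken as commercial; C2–C6 denote the lactone ring and C1′–C10′ the side chain counted from the ring.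

**Route**

Step 1
Reactants: 1 (Z)-3-iodoprop-2-enoic acid; 2 buta-1,3-diene
Product: 4 (6S)-6-ethenyl-5,6-dihydro-2H-pyran-2-one, via allylpalladium carboxylate 3 (not isolated)
Conditions: Pd2(dba)3 (2.5 mol %), BINOL-derived N,N-bis(1-phenylethyl)phosphoramidite (6 mol %; diastereomer with the axis unlike both benzylic centres, as the antipode that furnishes the 6S lactone), Ag2CO3 (0.6 equiv), 2 (4 equiv), toluene, 40 °C, sealed tube
Reagents that add atoms: none
Why: Proposed new method: oxidative addition of the C–I bond of 1 to zerovalent palladium and silver-assisted loss of iodide should give a five-membered vinylpalladium carboxylate chelate, which inserts one C=C of butadiene at its CH2 terminus (C4–C5 bond) to give the η3-allylpalladium carboxylate 3, whose carboxylate oxygen then attacks the substituted allyl terminus (O1–C6 bond) and returns zerovalent palladium. The closest known reaction type is the palladium-catalysed heteroannulation of 1,3-dienes by o-iodobenzoic acids to 3-vinyl-3,4-dihydroisocoumarins (Larock-type annulation), together with its chiral-ligand-controlled variants with o-iodophenols and o-iodoanilines; a vinylic iodo acid with butadiene under chiral control is the new element. The lactone ring closes in the 6-exo-trig sense (oxygen onto C6, the allyl π-system staying outside the ring as the vinyl group), the eight-membered alternative by attack at the far CH2 terminus being disfavoured. C6 is the only new stereocentre and is set in the C–O bond-forming step by the chiral phosphoramidite on palladium, because the two faces of 3 interconvert by η3–η1–η3 slippage through the unsubstituted allyl terminus (the S lactone is sought; one calibration run settles the choice of ligand enantiomer). The step needs insertion at a diene terminus, retention of the cis C3=C4 geometry, C–O closure faster than β-hydride elimination, and no re-ionisation of the allylic lactone product; the carboxylate chelate fixes the cis geometry and holds the oxygen next to the allyl unit, while the bulky monodentate ligand, mild temperature and iodide removal by silver favour C–O bond formation.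

Step 2
Reactants: 5 (R)-epichlorohydrin
Product: 6 (2R)-1-chloropent-4-en-2-ol
Conditions: CH2=CHMgBr (1.3 equiv), CuI (10 mol %), THF, −40 to −20 °C
Reagents that add atoms: vinylmagnesium bromide, C=C[Mg]Br
Why: Copper-catalysed Grignard opening of the epoxide at its unsubstituted CH2 (SN2) should leave the carbinol stereocentre and the primary chloride untouched.

Step 3
Reactants: 6; 7 2-methyl-1,3-dithiane
Product: 10 (2R)-1-(2-methyl-1,3-dithian-2-yl)pent-4-en-2-ol, via 2-lithio-2-methyl-1,3-dithiane 8 (not isolated), via (R)-2-allyloxirane 9 (not isolated)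
Conditions: 7 (2.2 equiv), n-BuLi (2.2 equiv), THF, −30 °C; then 6, −30 °C to rt
Reagents that add atoms: none
Why: The first equivalent of 8 should close the chlorohydrin to epoxide 9 (intramolecular Williamson reaction) and the second should open 9 at its terminal carbon (Corey–Seebach acyl-anion alkylation), so the carbinol configuration is retained.

Step 4
Reactants: 10
Product: 11 2-{(2R)-2-[(4-methoxybenzyl)oxy]pent-4-en-1-yl}-2-methyl-1,3-dithiane
Conditions: NaH, 4-MeOC6H4CH2Cl, n-Bu4NI (cat.), DMF, 0 °C to rt
Reagents that add atoms: 4-methoxybenzyl chloride, COc1ccc(CCl)cc1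
Why: Williamson etherification of the secondary alkoxide should proceed cleanly because the dithiane carbon is quaternary and carries no acidic hydrogen.

Step 5
Reactants: 11
Product: 12 (4R)-4-[(4-methoxybenzyl)oxy]hept-6-en-2-one
Conditions: MeI (excess), CaCO3, MeCN/H2O (9:1), 45 °C
Reagents that add atoms: water, O
Why: Alkylative dethioacetalisation (S-methylation, then hydrolysis) under carbonate buffer should unmask the methyl ketone without β-elimination of the PMB ether and without touching the alkene.

Step 6
Reactants: 12; 13 3-phenylpropanal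
Product: 16 (4R,8R)-8-hydroxy-4-[(4-methoxybenzyl)oxy]-10-phenyldec-1-en-6-one, via dicyclohexylboron enolate 14 (not isolated), via boron aldolate 15 (not isolated)
Conditions: (c-C6H11)2BCl, Et3N, Et2O, −78 to 0 °C; then 13, −78 to −20 °C; then MeOH, pH 7 buffer, H2O2, 0 °C
Reagents that add atoms: none
Why: The methyl-side boron enolate of a β-(4-methoxybenzyl)oxy methyl ketone is expected to add to the aldehyde with 1,5-anti induction (boron-mediated 1,5-anti aldol reaction), which sets C8′ as R from the bought C4′ centre.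

Step 7
Reactants: 16
Product: 18 (3R,5R,7R)-5-hydroxy-7-[(4-methoxybenzyl)oxy]-1-phenyldec-9-en-3-yl acetate, via acetaldehyde hemiacetal 17 (not isolated)
Conditions: SmI2 (30 mol %), CH3CHO (8 equiv), THF, −10 °C
Reagents that add atoms: acetaldehyde, CC=O
Why: In the Evans–Tishchenko reduction the samarium-bound hemiacetal 17 should deliver hydride intramolecularly to the ketone through a chair-like six-membered transition state, giving the 1,3-anti C6′ alcohol and leaving the acetyl group on the C8′ oxygen.

Step 8
Reactants: 4; 18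
Product: 19 (3R,5R,7R,9Z)-5-hydroxy-7-[(4-methoxybenzyl)oxy]-10-[(2S)-6-oxo-3,6-dihydro-2H-pyran-2-yl]-1-phenyldec-9-en-3-yl acetate
Conditions: 4 (3 equiv), Ru(κ2-O2NO)[κ2C,C-(1-adamantyl)(2,6-diisopropylphenyl)imidazolin-2-ylidene](=CH-C6H4-2-O-i-Pr) (Grubbs Z-selective nitrato catalyst, 7.5 mol %), THF, 35 °C, static vacuum
Reagents that add atoms: none
Why: Catalyst-controlled Z-selective olefin cross-metathesis, known for allylic-substituted terminal olefins, should form the C1′=C2′ bond through a side-bound all-syn metallacyclobutane, with excess 4 and ethene removal driving the cross product and the electron-poor ring C3=C4 bond staying inert.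

Step 9
Reactants: 19
Product: 20 (3R,5R,7R,9Z)-5,7-dihydroxy-10-[(2S)-6-oxo-3,6-dihydro-2H-pyran-2-yl]-1-phenyldec-9-en-3-yl acetate
Conditions: DDQ (1.5 equiv), CH2Cl2/pH 7 buffer (10:1), 0 °C
Reagents that add atoms: none
Why: Oxidative cleavage of the electron-rich PMB ether by DDQ in wet, buffered medium should free the C4′ hydroxyl while the acetate, the lactone and the Z-alkene are not oxidised.

**Compound list**

1 | (Z)-3-iodoprop-2-enoic acid | OC(=O)/C=C\I | starting material
2 | buta-1,3-diene | C=CC=C | starting material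
3 | allylpalladium carboxylate (η3-allyl over C6–C1′–C2′, drawn as its C6-bound η1 form, phosphoramidite on Pd omitted, C6 face interconverting) | [Pd]1OC(=O)/C=C\CC1C=C | intermediate
4 | (6S)-6-ethenyl-5,6-dihydro-2H-pyran-2-one | C=C[C@@H]1CC=CC(=O)O1 | intermediate
5 | (R)-epichlorohydrin, (2R)-2-(chloromethyl)oxirane | ClC[C@H]1CO1 | starting material
6 | (2R)-1-chloropent-4-en-2-ol | ClC[C@H](O)CC=C | intermediate
7 | 2-methyl-1,3-dithiane | CC1SCCCS1 | starting material
8 | 2-lithio-2-methyl-1,3-dithiane | [Li]C1(C)SCCCS1 | intermediate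
9 | (R)-2-allyloxirane, (2R)-2-(prop-2-en-1-yl)oxirane | C=CC[C@@H]1CO1 | intermediate
10 | (2R)-1-(2-methyl-1,3-dithian-2-yl)pent-4-en-2-ol | C=CC[C@@H](O)CC1(C)SCCCS1 | intermediate
11 | 2-{(2R)-2-[(4-methoxybenzyl)oxy]pent-4-en-1-yl}-2-methyl-1,3-dithiane | C=CC[C@@H](OCc1ccc(OC)cc1)CC1(C)SCCCS1 | intermediate
12 | (4R)-4-[(4-methoxybenzyl)oxy]hept-6-en-2-one | C=CC[C@@H](OCc1ccc(OC)cc1)CC(C)=O | intermediate
13 | 3-phenylpropanal | O=CCCc1ccccc1 | starting material
14 | dicyclohexylboron enolate of 12 (methyl-side enolate) | C=CC[C@@H](OCc1ccc(OC)cc1)CC(=C)OB(C1CCCCC1)C1CCCCC1 | intermediate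
15 | boron aldolate, O8-dicyclohexylboryl derivative of 16 | C=CC[C@@H](OCc1ccc(OC)cc1)CC(=O)C[C@H](OB(C1CCCCC1)C1CCCCC1)CCc1ccccc1 | intermediate
16 | (4R,8R)-8-hydroxy-4-[(4-methoxybenzyl)oxy]-10-phenyldec-1-en-6-one | C=CC[C@@H](OCc1ccc(OC)cc1)CC(=O)C[C@H](O)CCc1ccccc1 | intermediate
17 | hemiacetal of the C8 hydroxyl of 16 with acetaldehyde (samarium-bound; hemiacetal carbon of either configuration) | C=CC[C@@H](OCc1ccc(OC)cc1)CC(=O)C[C@H](OC(C)O)CCc1ccccc1 | intermediate
18 | (3R,5R,7R)-5-hydroxy-7-[(4-methoxybenzyl)oxy]-1-phenyldec-9-en-3-yl acetate | C=CC[C@@H](OCc1ccc(OC)cc1)C[C@@H](O)C[C@H](OC(C)=O)CCc1ccccc1 | intermediate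
19 | (3R,5R,7R,9Z)-5-hydroxy-7-[(4-methoxybenzyl)oxy]-10-[(2S)-6-oxo-3,6-dihydro-2H-pyran-2-yl]-1-phenyldec-9-en-3-yl acetate | CC(=O)O[C@H](CCc1ccccc1)C[C@H](O)C[C@H](OCc1ccc(OC)cc1)C/C=C\[C@@H]1CC=CC(=O)O1 | intermediate
20 | (3R,5R,7R,9Z)-5,7-dihydroxy-10-[(2S)-6-oxo-3,6-dihydro-2H-pyran-2-yl]-1-phenyldec-9-en-3-yl acetate (CNP0264384.1) | CC(=O)O[C@H](CCc1ccccc1)C[C@H](O)C[C@H](O)C/C=C\[C@@H]1CC=CC(=O)O1 | target

**Count and risks**

Total step count: 9. Longest linear sequence: 8 steps (steps 2–9, from 5).

Steps most likely to fail: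

1. Step 1 (annulation). What may go wrong: insufficient facial discrimination in the C–O bond-forming step, telomerisation of butadiene with the acid, β-hydride elimination of the allylpalladium intermediate, or racemisation of the allylic lactone by re-ionisation on zerovalent palladium. Fallback (known chemistry), setting out from 6 and coming back at 4: NaOH closes 6 to (R)-2-allyloxirane 9, here isolated by distillation. Dimethylsulfonium methylide (Me3SI, n-BuLi, THF) homologates the terminal epoxide to the allylic alcohol (3R)-hexa-1,5-dien-3-ol F1. Mitsunobu esterification with acrylic acid (PPh3, DIAD) inverts the carbinol and gives (3S)-hexa-1,5-dien-3-yl prop-2-enoate F2. Ring-closing metathesis with second-generation Grubbs catalyst, initiated at the unhindered allyl terminus, closes the six-membered lactone 4. This route also supplies configurationally defined 4 for assigning the product of step 1.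

2. Step 8 (Z-selective cross-metathesis). What may go wrong: slow turnover at the secondary, oxygen-bearing allylic position of 4, homodimerisation of 18, or erosion of Z geometry by secondary metathesis. Fallback, setting out from 18 and coming back at 19; the lactone is built on the chain instead of being coupled:
   - TESCl and imidazole give the silyl ether (3R,5R,7R)-7-[(4-methoxybenzyl)oxy]-1-phenyl-5-[(triethylsilyl)oxy]dec-9-en-3-yl acetate F3.
   - Z-selective cross-metathesis with the unhindered partner (Z)-but-2-ene-1,4-diol gives the Z-allylic alcohol (3R,5R,7R,9Z)-11-hydroxy-7-[(4-methoxybenzyl)oxy]-1-phenyl-5-[(triethylsilyl)oxy]undec-9-en-3-yl acetate F4.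
   - Dess–Martin periodinane with NaHCO3 gives the Z-enal (3R,5R,7R,9Z)-7-[(4-methoxybenzyl)oxy]-11-oxo-1-phenyl-5-[(triethylsilyl)oxy]undec-9-en-3-yl acetate F5, used at once.
   - Brown allylation with Ipc2B(allyl) of the (+)-α-pinene series (from (−)-Ipc2BOMe and allylmagnesium bromide, Et2O, −100 °C, ethanolamine work-up) is expected to give the 11S alcohol (3R,5R,7R,9Z,11S)-11-hydroxy-7-[(4-methoxybenzyl)oxy]-1-phenyl-5-[(triethylsilyl)oxy]tetradeca-9,13-dien-3-yl acetate F6.
   - Acryloyl chloride and i-Pr2NEt give the acrylate (3R,5R,7R,9Z,11S)-3-acetoxy-7-[(4-methoxybenzyl)oxy]-1-phenyl-5-[(triethylsilyl)oxy]tetradeca-9,13-dien-11-yl prop-2-enoate F7.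
   - Ring-closing metathesis with second-generation Grubbs catalyst gives the silylated lactone (3R,5R,7R,9Z)-7-[(4-methoxybenzyl)oxy]-10-[(2S)-6-oxo-3,6-dihydro-2H-pyran-2-yl]-1-phenyl-5-[(triethylsilyl)oxy]dec-9-en-3-yl acetate F8.
   - HF·pyridine removes the silyl group to give 19.

3. Step 9 (PMB removal). What may go wrong: capture of the oxidised benzylic position by the neighbouring C6′ hydroxyl (oxidative acetal formation) instead of hydrolysis, or acetyl migration between O8′ and O6′ on prolonged handling. Fallback, setting out from 19 and coming back at 20: DDQ under anhydrous conditions (4 Å sieves, CH2Cl2) is used on purpose to form the 4-methoxybenzylidene acetal of 20 across the syn C4′/C6′ diol F9, which is then hydrolysed with 80 % aqueous AcOH at rt to 20.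

**Further compounds**

F1 | step 1 | (3R)-hexa-1,5-dien-3-ol | C=CC[C@@H](O)C=C
F2 | step 1 | (3S)-hexa-1,5-dien-3-yl prop-2-enoate | C=CC[C@H](OC(=O)C=C)C=C
F3 | step 8 | (3R,5R,7R)-7-[(4-methoxybenzyl)oxy]-1-phenyl-5-[(triethylsilyl)oxy]dec-9-en-3-yl acetate | C=CC[C@@H](OCc1ccc(OC)cc1)C[C@@H](O[Si](CC)(CC)CC)C[C@H](OC(C)=O)CCc1ccccc1
F4 | step 8 | (3R,5R,7R,9Z)-11-hydroxy-7-[(4-methoxybenzyl)oxy]-1-phenyl-5-[(triethylsilyl)oxy]undec-9-en-3-yl acetate | OC/C=C\C[C@@H](OCc1ccc(OC)cc1)C[C@@H](O[Si](CC)(CC)CC)C[C@H](OC(C)=O)CCc1ccccc1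
F5 | step 8 | (3R,5R,7R,9Z)-7-[(4-methoxybenzyl)oxy]-11-oxo-1-phenyl-5-[(triethylsilyl)oxy]undec-9-en-3-yl acetate | O=C/C=C\C[C@@H](OCc1ccc(OC)cc1)C[C@@H](O[Si](CC)(CC)CC)C[C@H](OC(C)=O)CCc1ccccc1
F6 | step 8 | (3R,5R,7R,9Z,11S)-11-hydroxy-7-[(4-methoxybenzyl)oxy]-1-phenyl-5-[(triethylsilyl)oxy]tetradeca-9,13-dien-3-yl acetate | C=CC[C@H](O)/C=C\C[C@@H](OCc1ccc(OC)cc1)C[C@@H](O[Si](CC)(CC)CC)C[C@H](OC(C)=O)CCc1ccccc1
F7 | step 8 | (3R,5R,7R,9Z,11S)-3-acetoxy-7-[(4-methoxybenzyl)oxy]-1-phenyl-5-[(triethylsilyl)oxy]tetradeca-9,13-dien-11-yl prop-2-enoate | C=CC[C@H](OC(=O)C=C)/C=C\C[C@@H](OCc1ccc(OC)cc1)C[C@@H](O[Si](CC)(CC)CC)C[C@H](OC(C)=O)CCc1ccccc1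
F8 | step 8 | (3R,5R,7R,9Z)-7-[(4-methoxybenzyl)oxy]-10-[(2S)-6-oxo-3,6-dihydro-2H-pyran-2-yl]-1-phenyl-5-[(triethylsilyl)oxy]dec-9-en-3-yl acetate | CC(=O)O[C@H](CCc1ccccc1)C[C@H](O[Si](CC)(CC)CC)C[C@H](OCc1ccc(OC)cc1)C/C=C\[C@@H]1CC=CC(=O)O1
F9 | step 9 | 4-methoxybenzylidene acetal of 20 across the syn C4′/C6′ diol (all-cis 2,4,6-trisubstituted 1,3-dioxane) | CC(=O)O[C@H](CCc1ccccc1)C[C@H]1C[C@@H](C/C=C\[C@@H]2CC=CC(=O)O2)O[C@@H](c2ccc(OC)cc2)O1
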